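## The problem

Numbering the chain from the lactone carbonyl (C1) to the terminal methyl group (C12), target 23 consists of a 5,6-dihydro-2H-pyran-2-one (C1–C5, ring oxygen on C5), a 2,5-cis-disubstituted tetrahydrofuran (C7–C10) and a free carbinol C6 that joins the two rings; the C11 hydroxyl carries an (E)-caffeoyl ester. Five stereocentres must be set (5R, 6S, 7R, 10S, 11S): the ring is cis, the oxygen pairs at C6/C7 and C10/C11 are threo, and the pair at C5/C6 is erythro. The ring oxygen is α to both C6 and C11, so a chelate between it and an exocyclic aldehyde can steer a nucleophile to each threo relationship. C5 has no such neighbour and is best set in the event that forms the C5–C6 bond, and the cis relationship across the ring cannot be relayed from either side chain. The conjugated lactone (Michael acceptor, opened by base), the caffeate (second Michael acceptor, prone to acyl transfer) and the catechol (oxidised as its phenolate) tolerate neither strong base nor nucleophiles nor oxidants and must appear late. The two secondary hydroxyls at C6 and C11 must also be told apart. The enabling feature is that C1–C5 are the five carbons of cyclopentanone, with C1 as carbonyl carbon and C5 as α-carbon: C5 can be joined to C6 by an aldol reaction, and the lactone oxygen can then be inserted into the C1–C5 bond with retention at C5.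

## Retrosynthesis

**Caffeate and silyl groups (23 from 22, 22 from 18 and 21).** The C11–O acyl bond and three O–Si bonds are cut first. Esterifying last keeps the caffeate out of every enolate, oxidation and Lewis acid step; building the cinnamate by olefination on a C11 ester would cost extra steps. Alcohol 18 already holds all five stereocentres and the unsaturated lactone, and acid 21 is one step from a commercial acid. The forward reactions must acylate a secondary alcohol without breaking its C–O bond and free three hydroxyls with buffered fluoride.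

**C2=C3 alkene and C11 silyl ether (18 from 17, 17 from 14).** The C2=C3 π bond is removed, leading to the saturated lactone 14. Closing an acrylate by metathesis would deliver the alkene directly, but it needs C5 as a separately made homoallylic carbinol. Here 14 is what the ring expansion provides, so a dehydrogenation is the price. In 14 only C2 is enolisable and only C3 carries β-hydrogens, so the alkene can form in one place only. The triethylsilyl ether on the open C11 oxygen must then be cleaved beside the tert-butyldimethylsilyl ether on the crowded C6 oxygen.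

**Lactone ring (14 from 13, 13 from 11).** The C5–O and O–C1 bonds are cut and the C1–C5 bond is restored, which turns the lactone into the 2-(hydroxyalkyl)cyclopentanone 11. Lactonisation of a 5-hydroxy acid or an acrylate metathesis would both need C1–C4 as a functionalised chain and a C5 carbinol made by an addition that must go against chelation. The oxygen insertion takes all five carbons from a bulk carbocycle and only transfers a C5 configuration that already exists. The forward step must make C5, not C2, migrate, do so with retention, and leave the β-hydroxy ketone intact.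

**C5–C6 bond (11 from 9 and 10).** An aldol cut gives aldehyde 9 and the commercial enol silane 10. A closed transition state with a metal enolate of cyclopentanone would give the 5,6-anti adduct, because the ring fixes the enolate geometry. The open, chelated Mukaiyama variant is the one that can give the 5,6-syn, 6,7-syn adduct. The forward reaction must control the aldehyde face through the chelate (C6) and the relative topicity of the two partners (C5).

**C11–C12 bond and protecting groups (9 from 8, 8 from 7, 7 from 4 and 5).** Cutting the methyl group from C11 leads to aldehyde 4 and Grignard reagent 5. Taking C11 from the chiral pool would mean building the ring around it; here the ring oxygen directs the addition. The acetate that marks the C6 arm of 4 is consumed by the same reagent, and double silylation followed by direct oxidation of the primary silyl ether turns diol 7 into 9.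

**Ring and absolute configuration (4 from 3, 3 from 2, 2 from 1).** No skeletal bond is cut: the two enantiotopic arms of meso-diol 2 are differentiated, and 2 is the perhydro form of furan 1. This supplies C6–C11 in one commercial piece, makes the cis ring by syn delivery of hydrogen, and sets C7 and C10 in one enantiotopic-group selection.

**Protected acid (21 from 19).** Only O–Si bonds are cut; 19 is caffeic acid.

## Roads not taken

**Alternative 1:** The cut removes O–C7, O–C10 and the C6–O and C11–O bonds at once and leads to the open-chain dienoyl sultam A1. In the forward step KMnO4 adds across the electron-poor C6=C7 alkene, and the cyclic manganese ester then adds across C10=C11, closing the ring to give diol A2.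
- Merits: one step makes the ring and four stereocentres. Both threo relationships and the cis ring follow from syn additions to two E-alkenes, and the auxiliary sets the absolute sense without an enzyme.
- Weak points: A2 ends at C5 as an acyl group. The C5 stereocentre and C1–C4 are still missing and need an addition at C5 that runs against chelation, then acylation and ring closure. The C6 and C11 hydroxyls are freed together and must be differentiated afterwards. Facial control rests on the auxiliary alone under a strong oxidant.
- Comparison: in stereocentres per step this road is ahead of the chosen plan, which spends an enzymatic step and two substrate-controlled additions on the same four centres. The chosen plan sets against it that C5 is made together with C6, that the lactone carbons come in one commercial piece, and that the C6 and C11 hydroxyls arise at different stages and so are already differentiated.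

**Alternative 2:** The cut is O–C7 alone and leads to the cis-epoxy alcohol A3. Under acid the C10 hydroxyl opens the epoxide at C7 in a 5-exo mode with inversion, giving tetrahydrofuran diol A4 and releasing the C6 hydroxyl.
- Merits: the step is stereospecific, so the threo C6/C7 pair and the cis ring follow from the epoxide geometry and the C10 configuration. Conditions are mild and there is no question of relative topicity.
- Weak points: A3 requires an enantioselective epoxidation of a Z-allylic alcohol, a substrate class on which titanium tartrate epoxidation is slower and less selective than on E-isomers. It also needs a separately built C10/C11 pair. A4 is a C5,C6-diol, so C5 must be oxidised and its stereocentre and four more carbons added afterwards.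
- Comparison: the ring-forming event is more predictable than the aldol on which the chosen plan depends, and that is conceded. The chosen plan sets against it a ring that exists from the first step, no linear chain construction, and a C5 that is not an add-on.

**Alternative 3:** The cut is O–C10 and C10–H and leads to hydroxy ketone A5. Et3SiH and BF3·OEt2 convert A5 through its cyclic hemiketal and oxocarbenium ion into tetrahydrofuran A6.
- Merits: C6 and C7 come from an auxiliary-controlled glycolate syn-aldol, a reagent control the chosen plan does not have. C11 comes from the chiral pool and the route is convergent.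
- Weak points: the cis selectivity depends on the conformation of a five-membered oxocarbenium ion next to the silyloxy-bearing C11. The 4-methoxybenzyl ether and the imide are exposed to a Lewis acid and a silane, conditions that can ionise and reduce benzylic ethers. A6 again stops at an acyl C5.
- Comparison: for C6/C7 this road is more secure than the chosen one. The chosen plan sets against it that C10 is no selectivity question at all (hydrogenation of a furan) and that C5 and C1–C4 arrive with the aldol partner.

Key step: step 8

Assumption: in step 2 the lipase is taken to acylate the hydroxymethyl group on the R-configured ring carbon of 2 (the later C6 arm); the fallback for step 2 covers the opposite preference.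

## Route

Step 1
Reactants: 1 5-(hydroxymethyl)furan-2-carbaldehyde
Product: 2 [(2R,5S)-oxolane-2,5-diyl]dimethanol (cis, meso)
Conditions: H2 (60 bar), Raney Ni, EtOH, 100 °C
Reagents that add atoms: none
Why: Heterogeneous hydrogenation reduces the formyl group and then delivers hydrogen to one face of the adsorbed furan, so the two hydroxymethyl groups should end up cis. The product is meso, so no absolute configuration is at stake yet.

Step 2
Reactants: 2 [(2R,5S)-oxolane-2,5-diyl]dimethanol
Product: 3 [(2R,5S)-5-(hydroxymethyl)oxolan-2-yl]methyl acetate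
Conditions: Burkholderia cepacia lipase (Amano PS), vinyl acetate, t-BuOMe, r.t.
Reagents that add atoms: vinyl acetate, C=COC(C)=O
Why: Lipase-catalysed transesterification distinguishes the enantiotopic hydroxymethyl groups of the meso-diol (enzymatic desymmetrisation) and fixes C7 and C10 in absolute terms. The released vinyl alcohol tautomerises, so the acylation cannot reverse.

Step 3
Reactants: 3 [(2R,5S)-5-(hydroxymethyl)oxolan-2-yl]methyl acetate
Product: 4 [(2R,5S)-5-formyloxolan-2-yl]methyl acetate
Conditions: (COCl)2, DMSO, CH2Cl2, −78 °C; Et3N, −78 → 0 °C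
Reagents that add atoms: none
Why: Swern oxidation stops at the aldehyde and runs cold, so the α-alkoxy aldehyde should not epimerise at C10. The crude aldehyde is used at once.

Step 4
Reactants: 4 [(2R,5S)-5-formyloxolan-2-yl]methyl acetate; 5 methylmagnesium bromide
Product: 7 (1S)-1-[(2S,5R)-5-(hydroxymethyl)oxolan-2-yl]ethan-1-ol, via bromomagnesium alkoxide acetate 6 (not isolated)
Conditions: MgBr2·OEt2, CH2Cl2, −78 °C; MeMgBr (3.5 equiv, Et2O), −78 → 0 °C; aq. NH4Cl
Reagents that add atoms: none
Why: Magnesium bridges the aldehyde oxygen and the ring oxygen, and methyl adds to the chelate from the face opposite C9 (Cram-chelate Grignard addition), which should give the 10,11-threo carbinol with 11S configuration. On warming, the excess reagent cleaves the acetate of 6, so the diol is reached in one operation.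

Step 5
Reactants: 7 (1S)-1-[(2S,5R)-5-(hydroxymethyl)oxolan-2-yl]ethan-1-ol
Product: 8 (2S,5R)-2-[(1S)-1-(triethylsilyloxy)ethyl]-5-[(triethylsilyloxy)methyl]oxolane
Conditions: Et3SiCl, imidazole, DMF, 0 °C → r.t.
Reagents that add atoms: chlorotriethylsilane, CC[Si](Cl)(CC)CC
Why: Both hydroxyls are silylated under standard conditions (silyl ether formation). Triethylsilyl is chosen because it can later be removed from C11 beside a tert-butyldimethylsilyl ether.

Step 6
Reactants: 8 (2S,5R)-2-[(1S)-1-(triethylsilyloxy)ethyl]-5-[(triethylsilyloxy)methyl]oxolane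
Product: 9 (2R,5S)-5-[(1S)-1-(triethylsilyloxy)ethyl]oxolane-2-carbaldehyde
Conditions: (COCl)2, DMSO, CH2Cl2, −78 → −30 °C; Et3N, −78 °C → r.t.
Reagents that add atoms: none
Why: Under Swern conditions the activated sulfoxide cleaves the unhindered primary triethylsilyl ether and oxidises it directly to the aldehyde, leaving the secondary silyl ether in place (direct Swern oxidation of primary trialkylsilyl ethers). This saves a separate deprotection.

Step 7
Reactants: 9 (2R,5S)-5-[(1S)-1-(triethylsilyloxy)ethyl]oxolane-2-carbaldehyde; 10 1-(trimethylsilyloxy)cyclopentene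
Product: 11 (2R)-2-[(R)-hydroxy{(2R,5S)-5-[(1S)-1-(triethylsilyloxy)ethyl]oxolan-2-yl}methyl]cyclopentan-1-one
Conditions: MgBr2·OEt2 (3 equiv), CH2Cl2, −78 → −20 °C; aq. citric acid, THF, 0 °C
Reagents that add atoms: none
Why: In this chelation-controlled Mukaiyama aldol reaction, magnesium bound to the aldehyde oxygen and the ring oxygen exposes the C6 face opposite C8, which should set the 6,7-syn (threo) relationship. In the open transition state the enol ether carbon C4 should lie over the aldehyde hydrogen and away from the chelate, which leads to the 5,6-syn adduct; the silyl bulk of the C11 ether leaves only the α-chelate.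

Step 8
Reactants: 11 (2R)-2-[(R)-hydroxy{(2R,5S)-5-[(1S)-1-(triethylsilyloxy)ethyl]oxolan-2-yl}methyl]cyclopentan-1-one
Product: 13 (6R)-6-[(S)-hydroxy{(2R,5S)-5-[(1S)-1-(triethylsilyloxy)ethyl]oxolan-2-yl}methyl]oxan-2-one, via Criegee adduct 12 (not isolated)
Conditions: mCPBA, NaHCO3, CH2Cl2, 0 °C → r.t.
Reagents that add atoms: 3-chloroperbenzoic acid, OOC(=O)c1cccc(Cl)c1
Why: The peracid adds to the ketone of 11 to give the tetrahedral Criegee adduct 12, and the C1–C5 bond, held antiperiplanar to the breaking O–O bond, migrates from carbon to oxygen as 3-chlorobenzoate leaves (Baeyer–Villiger oxidation). The closest known reaction type is the oxidation of 2-substituted cyclopentanones, aldol adducts of cyclopentanone included, to 6-substituted δ-valerolactones. The six-membered lactone is not closed by a cyclisation; it arises by ring expansion of the five-membered ketone through a 1,2-shift that places oxygen between C1 and C5. No stereocentre is created: the migration is suprafacial and intramolecular, so the C5 configuration set in the aldol step is carried over with retention and the C5–C1 bond becomes C5–O (5R). The step needs regioselectivity between the two α-carbons, and the substrate secures it because the secondary, more electron-releasing C5 migrates in preference to the C2 methylene. It also needs the β-hydroxy ketone to survive, and solid NaHCO3 secures this by neutralising 3-chlorobenzoic acid, which holds back acid-catalysed retro-aldol cleavage, dehydration and loss of the triethylsilyl ether. Compound 11 has no alkene or other oxidisable group, so the peracid has no competing site.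

Step 9
Reactants: 13 (6R)-6-[(S)-hydroxy{(2R,5S)-5-[(1S)-1-(triethylsilyloxy)ethyl]oxolan-2-yl}methyl]oxan-2-one
Product: 14 (6R)-6-[(S)-(tert-butyldimethylsilyloxy){(2R,5S)-5-[(1S)-1-(triethylsilyloxy)ethyl]oxolan-2-yl}methyl]oxan-2-one
Conditions: t-BuMe2SiOTf, 2,6-lutidine, CH2Cl2, −78 → 0 °C
Reagents that add atoms: tert-butyldimethylsilyl trifluoromethanesulfonate, CC(C)(C)[Si](C)(C)OS(=O)(=O)C(F)(F)F
Why: The silyl triflate with a hindered pyridine base silylates the crowded C6 hydroxyl (silyl ether formation). The base is too weak to enolise or open the lactone.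

Step 10
Reactants: 14 (6R)-6-[(S)-(tert-butyldimethylsilyloxy){(2R,5S)-5-[(1S)-1-(triethylsilyloxy)ethyl]oxolan-2-yl}methyl]oxan-2-one
Product: 17 (6R)-6-[(S)-(tert-butyldimethylsilyloxy){(2R,5S)-5-[(1S)-1-(triethylsilyloxy)ethyl]oxolan-2-yl}methyl]-5,6-dihydro-2H-pyran-2-one, via C2-phenylselanyl lactone 15 (not isolated), via selenoxide 16 (not isolated)
Conditions: LiN(i-Pr)2, THF, −78 °C; PhSeBr, −78 °C; then H2O2 (30% aq.), pyridine, CH2Cl2, 0 °C → r.t.
Reagents that add atoms: none
Why: The kinetic lactone enolate is selenenylated at C2, and the derived selenoxide undergoes syn-elimination toward C3, the only carbon with β-hydrogens, so the alkene can form only at C2=C3 (selenoxide elimination). C5 and C6 are untouched because neither carries an acidic hydrogen.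

Step 11
Reactants: 17 (6R)-6-[(S)-(tert-butyldimethylsilyloxy){(2R,5S)-5-[(1S)-1-(triethylsilyloxy)ethyl]oxolan-2-yl}methyl]-5,6-dihydro-2H-pyran-2-one
Product: 18 (6R)-6-[(S)-(tert-butyldimethylsilyloxy){(2R,5S)-5-[(1S)-1-hydroxyethyl]oxolan-2-yl}methyl]-5,6-dihydro-2H-pyran-2-one
Conditions: HF·pyridine, pyridine, THF, 0 °C
Reagents that add atoms: none
Why: Buffered HF·pyridine should cleave the less hindered secondary triethylsilyl ether much faster than the tert-butyldimethylsilyl ether on the crowded C6 oxygen (selective desilylation). The weakly acidic medium leaves the unsaturated lactone alone.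

Step 12
Reactants: 19 (2E)-3-(3,4-dihydroxyphenyl)prop-2-enoic acid (caffeic acid)
Product: 21 (2E)-3-[3,4-bis(tert-butyldimethylsilyloxy)phenyl]prop-2-enoic acid, via tris-silyl caffeate 20 (not isolated)
Conditions: t-BuMe2SiCl, imidazole, DMF, r.t.; then AcOH, THF/H2O, r.t.
Reagents that add atoms: tert-butyldimethylsilyl chloride, CC(C)(C)[Si](C)(C)Cl
Why: Exhaustive silylation followed by mild hydrolysis removes only the labile silyl ester and leaves the two aryl silyl ethers (silyl protection of a catechol). The E-alkene is not touched.

Step 13
Reactants: 18 (6R)-6-[(S)-(tert-butyldimethylsilyloxy){(2R,5S)-5-[(1S)-1-hydroxyethyl]oxolan-2-yl}methyl]-5,6-dihydro-2H-pyran-2-one; 21 (2E)-3-[3,4-bis(tert-butyldimethylsilyloxy)phenyl]prop-2-enoic acid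
Product: 22 (1S)-1-[(2S,5R)-5-{(S)-(tert-butyldimethylsilyloxy)[(2R)-6-oxo-3,6-dihydro-2H-pyran-2-yl]methyl}oxolan-2-yl]ethyl (2E)-3-[3,4-bis(tert-butyldimethylsilyloxy)phenyl]prop-2-enoate
Conditions: DCC, DMAP, CH2Cl2, 0 °C → r.t.
Reagents that add atoms: none
Why: Steglich esterification acylates the only free hydroxyl; the C11–O bond is not broken, so C11 keeps its configuration. The neutral conditions spare the unsaturated lactone and the cinnamate geometry.

Step 14
Reactants: 22 (1S)-1-[(2S,5R)-5-{(S)-(tert-butyldimethylsilyloxy)[(2R)-6-oxo-3,6-dihydro-2H-pyran-2-yl]methyl}oxolan-2-yl]ethyl (2E)-3-[3,4-bis(tert-butyldimethylsilyloxy)phenyl]prop-2-enoate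
Product: 23 (1S)-1-[(2S,5R)-5-{(S)-hydroxy[(2R)-6-oxo-3,6-dihydro-2H-pyran-2-yl]methyl}oxolan-2-yl]ethyl (2E)-3-(3,4-dihydroxyphenyl)prop-2-enoate
Conditions: Bu4NF, AcOH (1:1), THF, 0 °C → r.t.
Reagents that add atoms: none
Why: Fluoride buffered with acetic acid should cleave the two aryl silyl ethers quickly and the hindered C6 silyl ether more slowly (fluoride-mediated desilylation). The buffer keeps the medium from becoming basic enough to open the lactone, transfer the caffeate or oxidise the catechol.

## Compound list

1 | 5-(hydroxymethyl)furan-2-carbaldehyde | O=Cc1ccc(CO)o1 | starting material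
2 | [(2R,5S)-oxolane-2,5-diyl]dimethanol (cis, meso) | OC[C@@H]1CC[C@H](CO)O1 | intermediate
3 | [(2R,5S)-5-(hydroxymethyl)oxolan-2-yl]methyl acetate | OC[C@@H]1CC[C@H](COC(C)=O)O1 | intermediate
4 | [(2R,5S)-5-formyloxolan-2-yl]methyl acetate | O=C[C@@H]1CC[C@H](COC(C)=O)O1 | intermediate
5 | methylmagnesium bromide | C[Mg]Br | starting material
6 | [(2R,5S)-5-[(1S)-1-hydroxyethyl]oxolan-2-yl]methyl acetate, present as its bromomagnesium alkoxide | C[C@H](O)[C@@H]1CC[C@H](COC(C)=O)O1 | intermediate (not isolated)
7 | (1S)-1-[(2S,5R)-5-(hydroxymethyl)oxolan-2-yl]ethan-1-ol | C[C@H](O)[C@@H]1CC[C@H](CO)O1 | intermediate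
8 | (2S,5R)-2-[(1S)-1-(triethylsilyloxy)ethyl]-5-[(triethylsilyloxy)methyl]oxolane | C[C@H](O[Si](CC)(CC)CC)[C@@H]1CC[C@H](CO[Si](CC)(CC)CC)O1 | intermediate
9 | (2R,5S)-5-[(1S)-1-(triethylsilyloxy)ethyl]oxolane-2-carbaldehyde | C[C@H](O[Si](CC)(CC)CC)[C@@H]1CC[C@H](C=O)O1 | intermediate
10 | 1-(trimethylsilyloxy)cyclopentene | C[Si](C)(C)OC1=CCCC1 | starting material
11 | (2R)-2-[(R)-hydroxy{(2R,5S)-5-[(1S)-1-(triethylsilyloxy)ethyl]oxolan-2-yl}methyl]cyclopentan-1-one | C[C@H](O[Si](CC)(CC)CC)[C@@H]1CC[C@H]([C@H](O)[C@H]2CCCC2=O)O1 | intermediate
12 | Criegee adduct of 11 with 3-chloroperbenzoic acid (1-hydroxy-1-peroxyester at the former carbonyl carbon, either configuration there) | C[C@H](O[Si](CC)(CC)CC)[C@@H]1CC[C@H]([C@H](O)[C@H]2CCCC2(O)OOC(=O)c3cccc(Cl)c3)O1 | intermediate (not isolated)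
13 | (6R)-6-[(S)-hydroxy{(2R,5S)-5-[(1S)-1-(triethylsilyloxy)ethyl]oxolan-2-yl}methyl]oxan-2-one | C[C@H](O[Si](CC)(CC)CC)[C@@H]1CC[C@H]([C@H](O)[C@H]2CCCC(=O)O2)O1 | intermediate
14 | (6R)-6-[(S)-(tert-butyldimethylsilyloxy){(2R,5S)-5-[(1S)-1-(triethylsilyloxy)ethyl]oxolan-2-yl}methyl]oxan-2-one | C[C@H](O[Si](CC)(CC)CC)[C@@H]1CC[C@H]([C@H](O[Si](C)(C)C(C)(C)C)[C@H]2CCCC(=O)O2)O1 | intermediate
15 | 3-(phenylselanyl) derivative of 14 (selenium on chain carbon C2, both epimers) | C[C@H](O[Si](CC)(CC)CC)[C@@H]1CC[C@H]([C@H](O[Si](C)(C)C(C)(C)C)[C@H]2CCC([Se]c3ccccc3)C(=O)O2)O1 | intermediate (not isolated)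
16 | selenoxide of 15 (both epimers at C2 and selenium) | C[C@H](O[Si](CC)(CC)CC)[C@@H]1CC[C@H]([C@H](O[Si](C)(C)C(C)(C)C)[C@H]2CCC([Se](=O)c3ccccc3)C(=O)O2)O1 | intermediate (not isolated)
17 | (6R)-6-[(S)-(tert-butyldimethylsilyloxy){(2R,5S)-5-[(1S)-1-(triethylsilyloxy)ethyl]oxolan-2-yl}methyl]-5,6-dihydro-2H-pyran-2-one | C[C@H](O[Si](CC)(CC)CC)[C@@H]1CC[C@H]([C@H](O[Si](C)(C)C(C)(C)C)[C@H]2CC=CC(=O)O2)O1 | intermediate
18 | (6R)-6-[(S)-(tert-butyldimethylsilyloxy){(2R,5S)-5-[(1S)-1-hydroxyethyl]oxolan-2-yl}methyl]-5,6-dihydro-2H-pyran-2-one | C[C@H](O)[C@@H]1CC[C@H]([C@H](O[Si](C)(C)C(C)(C)C)[C@H]2CC=CC(=O)O2)O1 | intermediate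
19 | (2E)-3-(3,4-dihydroxyphenyl)prop-2-enoic acid (caffeic acid) | OC(=O)/C=C/c1ccc(O)c(O)c1 | starting material
20 | tert-butyldimethylsilyl (2E)-3-[3,4-bis(tert-butyldimethylsilyloxy)phenyl]prop-2-enoate | CC(C)(C)[Si](C)(C)OC(=O)/C=C/c1ccc(O[Si](C)(C)C(C)(C)C)c(O[Si](C)(C)C(C)(C)C)c1 | intermediate (not isolated)
21 | (2E)-3-[3,4-bis(tert-butyldimethylsilyloxy)phenyl]prop-2-enoic acid | OC(=O)/C=C/c1ccc(O[Si](C)(C)C(C)(C)C)c(O[Si](C)(C)C(C)(C)C)c1 | intermediate
22 | (1S)-1-[(2S,5R)-5-{(S)-(tert-butyldimethylsilyloxy)[(2R)-6-oxo-3,6-dihydro-2H-pyran-2-yl]methyl}oxolan-2-yl]ethyl (2E)-3-[3,4-bis(tert-butyldimethylsilyloxy)phenyl]prop-2-enoate | C[C@H](OC(=O)/C=C/c1ccc(O[Si](C)(C)C(C)(C)C)c(O[Si](C)(C)C(C)(C)C)c1)[C@@H]1CC[C@H]([C@H](O[Si](C)(C)C(C)(C)C)[C@H]2CC=CC(=O)O2)O1 | intermediate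
23 | (1S)-1-[(2S,5R)-5-{(S)-hydroxy[(2R)-6-oxo-3,6-dihydro-2H-pyran-2-yl]methyl}oxolan-2-yl]ethyl (2E)-3-(3,4-dihydroxyphenyl)prop-2-enoate | C[C@H](OC(=O)/C=C/c1ccc(O)c(O)c1)[C@@H]1CC[C@H]([C@H](O)[C@H]2CC=CC(=O)O2)O1 | target

## Step count and least certain steps

Total step count: 14. Longest linear sequence: 13 steps (steps 1–11, 13 and 14); step 12 is a one-step side branch.

**Step 8 (key step).** The most likely failure is slow peracid addition to the hindered ketone, which would give retro-aldol cleavage or epimerisation at C5 time to compete; partial migration of the C2 methylene is the second concern. The fallback sets out from 11 and changes the order of events. The C6 hydroxyl is silylated first (t-BuMe2SiOTf, 2,6-lutidine, −78 °C) to give the silylated aldol ketone F1, which can no longer undergo retro-aldol cleavage. F1 is then ring-expanded with buffered peracid (mCPBA, NaHCO3, or CF3CO3H, Na2HPO4) and the route is rejoined directly at 14.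

**Step 7.** The relative topicity at C5/C6 may be poor, because the ring fixes the enol silane geometry and the preference in an open transition state can be modest; chelation control at C6 may also erode, and C5 may epimerise on work-up. The fallback sets out from 9 and replaces substrate control by auxiliary control:
- An Evans syn-aldol reaction of the dibutylboron enolate of the acyl oxazolidinone F2 (Bu2BOTf, i-Pr2NEt, CH2Cl2, −78 → 0 °C) with 9 should give the syn-aldol imide F3 through a closed transition state.
- Transamination (AlMe3, MeNHOMe·HCl) gives the Weinreb amide F4, and silylation (t-BuMe2SiOTf, 2,6-lutidine) gives the silyl ether F5.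
- Iodine–lithium exchange (t-BuLi, Et2O/pentane, −78 °C) and intramolecular acylation of the amide close the cyclopentanone and give F1, which is ring-expanded as described for step 8 to rejoin the route at 14.

**Step 4.** Solvent-bound magnesium may compete with the chelate, so that facial selectivity at C11 drops; the small, polar diol may also be lost on aqueous work-up. The fallback sets out from 4 and sets C11 by reduction instead of addition:
- One equivalent of MeMgBr at −78 °C with a cold quench gives 6 together with its C11 epimer F6.
- Oxidation of the mixture (Dess–Martin periodinane, NaHCO3) gives the methyl ketone F7.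
- Felkin–Anh reduction with the bulky, non-chelating Li[(s-Bu)3BH] (THF, −78 °C) should return 6 alone.
- Methanolysis (K2CO3, MeOH) gives 7.

**Step 2.** The enzyme may discriminate the enantiotopic arms insufficiently or in the opposite sense, and over-acylation to the diester may occur. The fallback sets out from 2 and uses the hydrolytic mode. Acetylation (Ac2O, pyridine) gives the meso-diacetate F8, and the same lipase in pH 7 phosphate buffer hydrolyses the ester on the arm it would otherwise have acylated. An enzyme with the opposite preference therefore still gives 3.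

**Step 6.** Cleavage may not distinguish well enough between the primary and the secondary silyl ether, with loss of the C11 silyl group or incomplete conversion. The fallback sets out from 8 and separates the two events. Selective solvolysis of the primary silyl ether (PPTS, MeOH/CH2Cl2, −10 °C) gives the primary alcohol F9, and oxidation (Dess–Martin periodinane, NaHCO3, CH2Cl2) rejoins the route at 9.

## Further compounds

F1 | step 8 | (2R)-2-[(R)-(tert-butyldimethylsilyloxy){(2R,5S)-5-[(1S)-1-(triethylsilyloxy)ethyl]oxolan-2-yl}methyl]cyclopentan-1-one | C[C@H](O[Si](CC)(CC)CC)[C@@H]1CC[C@H]([C@H](O[Si](C)(C)C(C)(C)C)[C@H]2CCCC2=O)O1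
F2 | step 7 | (4R)-4-benzyl-3-(5-iodopentanoyl)-1,3-oxazolidin-2-one | O=C(CCCCI)N1[C@H](Cc2ccccc2)COC1=O
F3 | step 7 | (4R)-4-benzyl-3-{(2R)-2-[(R)-hydroxy{(2R,5S)-5-[(1S)-1-(triethylsilyloxy)ethyl]oxolan-2-yl}methyl]-5-iodopentanoyl}-1,3-oxazolidin-2-one | C[C@H](O[Si](CC)(CC)CC)[C@@H]1CC[C@H]([C@H](O)[C@H](C(=O)N2[C@H](Cc3ccccc3)COC2=O)CCCI)O1
F4 | step 7 | (2R)-2-[(R)-hydroxy{(2R,5S)-5-[(1S)-1-(triethylsilyloxy)ethyl]oxolan-2-yl}methyl]-5-iodo-N-methoxy-N-methylpentanamide | C[C@H](O[Si](CC)(CC)CC)[C@@H]1CC[C@H]([C@H](O)[C@H](C(=O)N(C)OC)CCCI)O1
F5 | step 7 | (2R)-2-[(R)-(tert-butyldimethylsilyloxy){(2R,5S)-5-[(1S)-1-(triethylsilyloxy)ethyl]oxolan-2-yl}methyl]-5-iodo-N-methoxy-N-methylpentanamide | C[C@H](O[Si](CC)(CC)CC)[C@@H]1CC[C@H]([C@H](O[Si](C)(C)C(C)(C)C)[C@H](C(=O)N(C)OC)CCCI)O1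
F6 | step 4 | [(2R,5S)-5-[(1R)-1-hydroxyethyl]oxolan-2-yl]methyl acetate | C[C@@H](O)[C@@H]1CC[C@H](COC(C)=O)O1
F7 | step 4 | [(2R,5S)-5-acetyloxolan-2-yl]methyl acetate | CC(=O)[C@@H]1CC[C@H](COC(C)=O)O1
F8 | step 2 | [(2R,5S)-oxolane-2,5-diyl]dimethanediyl diacetate (cis, meso) | CC(=O)OC[C@@H]1CC[C@H](COC(C)=O)O1
F9 | step 6 | {(2R,5S)-5-[(1S)-1-(triethylsilyloxy)ethyl]oxolan-2-yl}methanol | C[C@H](O[Si](CC)(CC)CC)[C@@H]1CC[C@H](CO)O1
A1 | alternative 1 | N-[(2E,6E)-octa-2,6-dienoyl]bornane-10,2-sultam | CC1(C)[C@H]2CC[C@@]13CS(=O)(=O)N(C(=O)/C=C/CC/C=C/C)[C@H]3C2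
A2 | alternative 1 | N-acyl sultam of the threo,cis,threo tetrahydrofuran diol (C5 to C12) | CC1(C)[C@H]2CC[C@@]13CS(=O)(=O)N(C(=O)[C@@H](O)[C@H]4CC[C@@H]([C@H](C)O)O4)[C@H]3C2
A3 | alternative 2 | cis-C6,C7-epoxy alcohol with free C5 and C10 hydroxyls and C11 4-methoxybenzyl ether | C[C@H](OCc1ccc(OC)cc1)[C@@H](O)CC[C@H]1[C@@H](CO)O1
A4 | alternative 2 | cis-tetrahydrofuran C5,C6-diol with C11 4-methoxybenzyl ether | C[C@H](OCc1ccc(OC)cc1)[C@@H]1CC[C@H]([C@H](O)CO)O1
A5 | alternative 3 | C7-hydroxy C10-ketone acyl oxazolidinone with C6 4-methoxybenzyl ether and C11 silyl ether | C[C@H](O[Si](C)(C)C(C)(C)C)C(=O)CC[C@@H](O)[C@H](OCc1ccc(OC)cc1)C(=O)N1[C@@H](Cc2ccccc2)COC1=O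
A6 | alternative 3 | cis-tetrahydrofuran acyl oxazolidinone (C5 to C12) | C[C@H](O[Si](C)(C)C(C)(C)C)[C@@H]1CC[C@H]([C@H](OCc2ccc(OC)cc2)C(=O)N2[C@@H](Cc3ccccc3)COC2=O)O1
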